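In blue, the flask asked about, E could not have left one X at a time: by 5.00 h it had lost 61.6% of its charge, more than the 60.0% of X charged per E. So some E went by E + J → L.

| flask | E | X | temperature | remark | time |
|---|---|---|---|---|---|
| blue | 1 M | 0.60 M | 25 °C | the very flask that is asked about, followed so far |  |
| teal | 1 M | 0.60 M | 10 °C | run made earlier |  |
| flask | 1.0 M | 0.600 M | 25 °C |  | 5.0 h |

| run | time / h | J / % | E / % |
|---|---|---|---|
| blue | 0.417 | 23.3 | 75.4 |
| blue | 0.833 | 33.4 | 63.5 |
| blue | 1.33 | 38.4 | 55.1 |
| blue | 2.50 | 42.7 | 45.0 |
| blue | 5.00 | 42.1 | 38.4 |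
| teal | 0.833 | 13.0 | 87.0 |
| teal | 2.00 | 24.1 | 73.7 |
| teal | 3.00 | 30.4 | 66.4 |
| teal | 5.00 | 36.1 | 57.1 |
| teal | 10.0 | 42.2 | 47.1 |

(standard deviation of a reading: 0.5 percentage points)

- Monday's: at 5.0 h raise the temperature by 10 K, then wait 10 h
- Thursday's: at 5.0 h take out 90% of the Z then present, then wait 10 h
- Saturday's: change nothing and wait 10 h more
- Sunday's: at 5.0 h add X, 50.0% of the amount charged, then wait 10 h

- a species is counted by the E in it: one L counts as two
- additions bring no volume worth counting
- what was read earlier has a scatter of 0.5 percentage points, one standard deviation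
- steps that have been proposed: E + X -> Z + J; J + X -> Z + D; E + J -> L

1. J, in percent of the E first charged, at 5.0 h
2. the remedy with the largest gain of J, or "none" below 2 percentage points (Monday's / Thursday's / Saturday's / Sunday's / none)
3. J present, in percent of the E first charged, after Thursday's
4. J present, in percent of the E first charged, after Sunday's

I called the constants of E + X → Z + J and E + J → L kJ and kL, and divided the rate of making J by the rate of losing it to L. E and time drop out, leaving ρ = s·X/J, where s = kJ/kL is a selectivity factor. J stops climbing near ρ = 1 while D stays small. From blue's first fall of E, and from the rise of the missing E (neither E nor J) between the last two readings, I read s = 17.3.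

Counting all missing E as L, the balance left 0.0815 M of X, and ρ = 3.35. But J read flat, 42.7% then 42.1%, so that link was weak. I reforged it by setting ρ = 1: X, the limiting reagent, stood near 0.0243 M, and the difference put D near 3.81%.

Sunday's adds 0.300 M of X, lifting ρ to 13.3. I allowed 0.5 of that X as net J, and took J's drain to L, one J for every two E missing, at 0.5 of blue's late pace, 7.20% over the wait. That gave me 49.9%. The other remedies bring no X, and I expected J to fall in them.

The forecast gave 42.1%, none, 36% after Thursday's and 43% after Sunday's, “less any D”. On Sunday's we differed.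

The flask gave 42.5%, and Sunday's won with 48.1%, a gain of 5.7 percentage points, while Thursday's left J at 33.3%.

    E + X → Z + J (k = 4.00 × 10⁻⁴ M⁻¹ s⁻¹, Ea = 69.0 kJ mol⁻¹)
    J + X → Z + D (k = 8.30 × 10⁻⁵ M⁻¹ s⁻¹, Ea = 60.0 kJ mol⁻¹)
    E + J → L (k = 2.20 × 10⁻⁵ M⁻¹ s⁻¹, Ea = 68.0 kJ mol⁻¹)
    (constants at 25 °C)

At 5.00 h the flask kept 1.44% of its X, so s gives ρ = 0.352, and J was being made at 0.342 of the rate it was used up, each step taken net.

In a neighbour flask charged with 0.24 M of X, taking J equal to that charge puts ρ = 1 at 0.0139 M of X. That neighbour, as computed, stood below this X, with 0.29% of its X left, J at 17.6% and E at 71.6%.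

The data are simulated from invented constants, noise included.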